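**Strategy.** Ring A (C1–C6, the methoxy-enedione ring) is disconnected at its enol-ether double bond C2=C3 and at the C5–C6 bond to the spiro carbon. In one operation the enolate of a cyclohexenyl keto ylide is C-acylated anti to the isopropyl group by methyl 3-chloro-2,2-dimethyl-3-oxopropanoate, which sets quaternary C6, and the ylide then olefinates the methyl ester, so the ester OMe becomes the C3 enol-ether OMe with no regiochemical choice. The step exploits the vinylogous ester C1(=O)–C2(Me)=C3(OMe) flanked by non-enolisable quaternary C4 and C6. The precursor is a keto phosphorane on a cyclohexene ring made by an enantioselective Diels–Alder reaction of myrcene.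

Key step: step 6

Remark 1: the (R)-oxazaborolidinium salt is written in step 1 on the premise that it steers myrcene to the C2-Re/C3-Re face of ketone-bound 2; if the sense is the opposite, the mirror-image catalyst is used.
Remark 2: compound 9 is taken as a catalogue compound.

Step 1
Reactants: 1 myrcene; 2 methyl (2E)-4-oxopent-2-enoate
Product: 3 methyl (1R,6R)-6-acetyl-3-(4-methylpent-3-en-1-yl)cyclohex-3-ene-1-carboxylate
Conditions: (R)-3,3-diphenyl-1-(2-methylphenyl)tetrahydro-1H,3H-pyrrolo[1,2-c][1,3,2]oxazaborole (20 mol %), HNTf2 (18 mol %), CH2Cl2, −78 to −40 °C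
Reagents that add atoms: none
Why: Catalytic enantioselective Diels–Alder reaction in which the boron cation binds the more basic ketone carbonyl, so the nucleophilic CH2 terminus of myrcene (the one on the substituted diene carbon) bonds to the ester-bearing carbon and the acetyl-bearing carbon ends para to the side chain; the E alkene gives the trans adduct and the catalyst face selection sets C6 (and C1) as (1R,6R).

Step 2
Reactants: 3 methyl (1R,6R)-6-acetyl-3-(4-methylpent-3-en-1-yl)cyclohex-3-ene-1-carboxylate
Product: 4 methyl (1R,6R)-3-(4-methylpent-3-en-1-yl)-6-(prop-1-en-2-yl)cyclohex-3-ene-1-carboxylate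
Conditions: Zn, CH2Br2, TiCl4, THF, 0 °C; then 3 in CH2Cl2, rt
Reagents that add atoms: dibromomethane, BrCBr
Why: Takai–Lombardo methylenation is non-basic, so the ketone should be converted to the 1,1-disubstituted alkene without epimerising C6 and without attack on the ester.

Step 3
Reactants: 4 methyl (1R,6R)-3-(4-methylpent-3-en-1-yl)-6-(prop-1-en-2-yl)cyclohex-3-ene-1-carboxylate
Product: 5 methyl (1R,6S)-3-(4-methylpent-3-en-1-yl)-6-(propan-2-yl)cyclohex-3-ene-1-carboxylate
Conditions: H2 (1 atm), RhCl(PPh3)3 (5 mol %), benzene/EtOH, rt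
Reagents that add atoms: none
Why: Homogeneous hydrogenation with RhCl(PPh3)3 reduces 1,1-disubstituted alkenes much faster than trisubstituted ones, so only the isopropenyl group should be saturated; no stereocentre is created (the C6 descriptor changes by priority only).

Step 4
Reactants: 5 methyl (1R,6S)-3-(4-methylpent-3-en-1-yl)-6-(propan-2-yl)cyclohex-3-ene-1-carboxylate
Product: 6 (1R,6S)-3-(4-methylpent-3-en-1-yl)-6-(propan-2-yl)cyclohex-3-ene-1-carboxylic acid
Conditions: LiOH, THF/MeOH/H2O, 50 °C; then 1 M HCl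
Reagents that add atoms: lithium hydroxide, [Li+].[OH-]
Why: Ester saponification; C6 carries no acidic hydrogen, and epimerisation at C1 would be harmless because C1 is planarised in step 6.

Step 5
Reactants: 6 (1R,6S)-3-(4-methylpent-3-en-1-yl)-6-(propan-2-yl)cyclohex-3-ene-1-carboxylic acid
Product: 8 1-[(1R,6S)-3-(4-methylpent-3-en-1-yl)-6-(propan-2-yl)cyclohex-3-en-1-yl]-2-(triphenyl-λ5-phosphanylidene)propan-1-one, via acid chloride 7 (not isolated)
Conditions: 1-chloro-N,N,2-trimethylprop-1-en-1-amine, CH2Cl2, 0 °C to rt; then Ph3P=CHCH3 (2.2 equiv, from ethyltriphenylphosphonium bromide and NaN(SiMe3)2), THF, −78 °C to rt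
Reagents that add atoms: ethyltriphenylphosphonium bromide, CC[P+](c1ccccc1)(c1ccccc1)c1ccccc1.[Br-]; 1-chloro-N,N,2-trimethylprop-1-en-1-amine, CC(C)=C(Cl)N(C)C (chlorine of 7 only)
Why: Acylation of a non-stabilised ylide by an acid chloride followed by transylidation with the second equivalent should give the stable keto ylide, and the neutral chlorination spares the two trisubstituted alkenes.

Step 6
Reactants: 8 1-[(1R,6S)-3-(4-methylpent-3-en-1-yl)-6-(propan-2-yl)cyclohex-3-en-1-yl]-2-(triphenyl-λ5-phosphanylidene)propan-1-one; 9 methyl 3-chloro-2,2-dimethyl-3-oxopropanoate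
Product: 12 (6R,11S)-3-methoxy-2,4,4-trimethyl-8-(4-methylpent-3-en-1-yl)-11-(propan-2-yl)spiro[5.5]undeca-2,8-diene-1,5-dione, via lithium ylide enolate 10 (not isolated), via acylated keto ylide 11 (not isolated)
Conditions: LiN(iPr)2, THF, −78 to 0 °C; 9, −78 °C to rt; then xylene, 140 °C
Reagents that add atoms: none
Why: Proposed new method: LiN(iPr)2 removes the only enolisable hydrogen of 8 (ring C1–H, alpha-prime to the ylide carbonyl) to give ylide enolate 10, which is C-acylated by 9 to 11; on heating, the ylide carbon adds to the methyl ester carbonyl and the oxaphosphetane collapses to Ph3P=O and the C2=C3 enol ether, so the ester methoxy group becomes the enol-ether methoxy group and no regioisomer can arise. The closest known reaction types are the gamma-alkylation and aldol reactions of lithiated acylmethylenephosphoranes, the C-acylation of hindered ester enolates by acid chlorides, and the intramolecular Wittig olefination of ester carbonyls by stabilised ylides (tetronates from alpha-hydroxy esters and Ph3P=C=C=O); the pairing of a keto-stabilised ylide with an unactivated ester in a carbocyclic closure is the untested part. Ring A closes in the 6-exo-trig mode (ylide carbon onto the ester C=O) followed by [2+2] cycloreversion. The spiro stereocentre is set in the acylation: allylic strain in the exocyclic enolate turns the neighbouring isopropyl group pseudo-axial, so 9 enters anti to it and the ylide-bearing carbonyl (C1 of 12) ends cis to isopropyl, which is (6R). The step needs C- over O-acylation and olefination of the ester and not of the C5 ketone; the first is favoured because the ylide carbon is a strong donor that makes 10 behave like an ester or amide enolate, the second by geometry (attack at the ketone would need a four-membered ring), by the gem-dialkyl effect of quaternary C4 and C6, and by the absence of any enolisable hydrogen in 11.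

**Compound list**
1 | myrcene (7-methyl-3-methylideneocta-1,6-diene) | C=CC(=C)CCC=C(C)C | starting material
2 | methyl (2E)-4-oxopent-2-enoate | COC(=O)/C=C/C(C)=O | starting material
3 | methyl (1R,6R)-6-acetyl-3-(4-methylpent-3-en-1-yl)cyclohex-3-ene-1-carboxylate | COC(=O)[C@@H]1CC(CCC=C(C)C)=CC[C@H]1C(C)=O | intermediate
4 | methyl (1R,6R)-3-(4-methylpent-3-en-1-yl)-6-(prop-1-en-2-yl)cyclohex-3-ene-1-carboxylate | COC(=O)[C@@H]1CC(CCC=C(C)C)=CC[C@H]1C(C)=C | intermediate
5 | methyl (1R,6S)-3-(4-methylpent-3-en-1-yl)-6-(propan-2-yl)cyclohex-3-ene-1-carboxylate | COC(=O)[C@@H]1CC(CCC=C(C)C)=CC[C@H]1C(C)C | intermediate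
6 | (1R,6S)-3-(4-methylpent-3-en-1-yl)-6-(propan-2-yl)cyclohex-3-ene-1-carboxylic acid | OC(=O)[C@@H]1CC(CCC=C(C)C)=CC[C@H]1C(C)C | intermediate
7 | (1R,6S)-3-(4-methylpent-3-en-1-yl)-6-(propan-2-yl)cyclohex-3-ene-1-carbonyl chloride | ClC(=O)[C@@H]1CC(CCC=C(C)C)=CC[C@H]1C(C)C | intermediate
8 | 1-[(1R,6S)-3-(4-methylpent-3-en-1-yl)-6-(propan-2-yl)cyclohex-3-en-1-yl]-2-(triphenyl-λ5-phosphanylidene)propan-1-one | CC(=P(c1ccccc1)(c1ccccc1)c1ccccc1)C(=O)[C@@H]1CC(CCC=C(C)C)=CC[C@H]1C(C)C | intermediate
9 | methyl 3-chloro-2,2-dimethyl-3-oxopropanoate | COC(=O)C(C)(C)C(Cl)=O | starting material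
10 | lithium enolate of 8 (exocyclic enolate at ring C1, 6S) | [Li+].[O-]C(=C1CC(CCC=C(C)C)=CC[C@H]1C(C)C)C(C)=P(c1ccccc1)(c1ccccc1)c1ccccc1 | intermediate
11 | methyl 2,2-dimethyl-3-oxo-3-[(1S,6S)-3-(4-methylpent-3-en-1-yl)-6-(propan-2-yl)-1-[2-(triphenyl-λ5-phosphanylidene)propanoyl]cyclohex-3-en-1-yl]propanoate | CC(=P(c1ccccc1)(c1ccccc1)c1ccccc1)C(=O)[C@]1(CC(CCC=C(C)C)=CC[C@H]1C(C)C)C(=O)C(C)(C)C(=O)OC | intermediate
12 | (6R,11S)-3-methoxy-2,4,4-trimethyl-8-(4-methylpent-3-en-1-yl)-11-(propan-2-yl)spiro[5.5]undeca-2,8-diene-1,5-dione | COC1=C(C)C(=O)[C@]2(CC(CCC=C(C)C)=CC[C@H]2C(C)C)C(=O)C1(C)C | target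

**Step count and risks**
Total steps: 6. Longest linear sequence: 6 (1 and 2 to 3, then 4, 5, 6, 8 and 12).

Steps most likely to fail:

Step 6. The keto-stabilised ylide may fail to add to the hindered, unactivated ester carbonyl, so that 11 persists or decomposes on prolonged heating. The fallback sets out from 11, isolated after the acylation at room temperature, and returns at 12 by a classical Dieckmann route. Reductive removal of phosphorus (Zn, AcOH, rt) gives the ethyl ketone methyl 2,2-dimethyl-3-oxo-3-[(1R,6S)-3-(4-methylpent-3-en-1-yl)-1-propanoyl-6-(propan-2-yl)cyclohex-3-en-1-yl]propanoate F1. Its only enolisable position is the propanoyl CH2, so KOtBu in THF should close ring A by Dieckmann condensation to (6R,11S)-2,2,4-trimethyl-8-(4-methylpent-3-en-1-yl)-11-(propan-2-yl)spiro[5.5]undec-8-ene-1,3,5-trione F2. O-methylation (Me2SO4, K2CO3, acetone) then gives 12. This last operation is expected to favour the less hindered oxygen next to the gem-dimethyl carbon, but the regioisomeric enol ether must be separated and can be hydrolysed back to F2.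

Step 1. The catalyst may bind the ester carbonyl of 2 in competition with the ketone, which would erode both the regiochemistry and the facial selectivity of the cycloaddition. The fallback sets out from 1 and returns at 3. An iminium-catalysed Diels–Alder reaction of 1 with methyl (2E)-4-oxobut-2-enoate is used, with (2S,5S)-5-benzyl-2-tert-butyl-3-methylimidazolidin-4-one trifluoroacetate or its mirror image, whichever delivers the (1R,6R) adduct. The iminium ion is the only strongly activating group, so the same regiochemistry should result, giving methyl (1R,6R)-6-formyl-3-(4-methylpent-3-en-1-yl)cyclohex-3-ene-1-carboxylate F3. MeMgBr in THF at −78 °C should add to the aldehyde alone and give methyl (1R,6R)-6-(1-hydroxyethyl)-3-(4-methylpent-3-en-1-yl)cyclohex-3-ene-1-carboxylate F4 as a carbinol mixture. Oxidation with 1,1,1-triacetoxy-1,1-dihydro-1,2-benziodoxol-3(1H)-one in CH2Cl2 then gives 3.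

Step 5. The basic ylide may dehydrochlorinate 7 to the ketene, which then dimerises or is olefinated to an allene, in place of the acyl transfer. The fallback sets out from 6 and returns at 8 by building the ylide from an alpha-bromo ketone. EtLi (2.2 equiv, Et2O, 0 °C) converts the acid into 1-[(1R,6S)-3-(4-methylpent-3-en-1-yl)-6-(propan-2-yl)cyclohex-3-en-1-yl]propan-1-one F5. Kinetic enolisation at the unhindered CH2 (LiN(SiMe3)2, THF, −78 °C) and trapping with N-bromosuccinimide gives 2-bromo-1-[(1R,6S)-3-(4-methylpent-3-en-1-yl)-6-(propan-2-yl)cyclohex-3-en-1-yl]propan-1-one F6. PPh3 in toluene at 80 °C gives {1-oxo-1-[(1R,6S)-3-(4-methylpent-3-en-1-yl)-6-(propan-2-yl)cyclohex-3-en-1-yl]propan-2-yl}triphenylphosphonium bromide F7, and aqueous NaOH/CH2Cl2 liberates 8.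

**Further compounds**
F1 | step 6 | methyl 2,2-dimethyl-3-oxo-3-[(1R,6S)-3-(4-methylpent-3-en-1-yl)-1-propanoyl-6-(propan-2-yl)cyclohex-3-en-1-yl]propanoate | CCC(=O)[C@]1(CC(CCC=C(C)C)=CC[C@H]1C(C)C)C(=O)C(C)(C)C(=O)OC
F2 | step 6 | (6R,11S)-2,2,4-trimethyl-8-(4-methylpent-3-en-1-yl)-11-(propan-2-yl)spiro[5.5]undec-8-ene-1,3,5-trione | CC1C(=O)[C@]2(CC(CCC=C(C)C)=CC[C@H]2C(C)C)C(=O)C(C)(C)C1=O
F3 | step 1 | methyl (1R,6R)-6-formyl-3-(4-methylpent-3-en-1-yl)cyclohex-3-ene-1-carboxylate | COC(=O)[C@@H]1CC(CCC=C(C)C)=CC[C@H]1C=O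
F4 | step 1 | methyl (1R,6R)-6-(1-hydroxyethyl)-3-(4-methylpent-3-en-1-yl)cyclohex-3-ene-1-carboxylate | COC(=O)[C@@H]1CC(CCC=C(C)C)=CC[C@H]1C(C)O
F5 | step 5 | 1-[(1R,6S)-3-(4-methylpent-3-en-1-yl)-6-(propan-2-yl)cyclohex-3-en-1-yl]propan-1-one | CCC(=O)[C@@H]1CC(CCC=C(C)C)=CC[C@H]1C(C)C
F6 | step 5 | 2-bromo-1-[(1R,6S)-3-(4-methylpent-3-en-1-yl)-6-(propan-2-yl)cyclohex-3-en-1-yl]propan-1-one | CC(Br)C(=O)[C@@H]1CC(CCC=C(C)C)=CC[C@H]1C(C)C
F7 | step 5 | {1-oxo-1-[(1R,6S)-3-(4-methylpent-3-en-1-yl)-6-(propan-2-yl)cyclohex-3-en-1-yl]propan-2-yl}triphenylphosphonium bromide | CC(C(=O)[C@@H]1CC(CCC=C(C)C)=CC[C@H]1C(C)C)[P+](c1ccccc1)(c1ccccc1)c1ccccc1.[Br-]
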